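## Retrosynthetic overview

1. Endgame: global desilylation. The free 7-OH is installed just before it, by sterically controlled C7–H borylation/oxidation of the 7-deoxy 3,5-digallate, so O-5 and O-7 never compete.
2. Both esters come from one double esterification of a (2R,3R)-5-hydroxyflavan-3-ol (B ring silylated) with silylated gallic acid. The acid is made from 4-bromophenol by Duff, double Dakin, silylation and carboxylation.
3. C2 and C3 are both set by dynamic kinetic resolution (transfer hydrogenation) of a racemic 5-hydroxyflavan-3-one.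
4. Key step: the flavan-3-one arises by oxidative furan-to-pyranone ring expansion of an aryl furyl carbinol built on 6,7-dihydrobenzofuran-4(5H)-one. The cyclohexenone aromatises to ring A in the same pot.
5. Ring order: first the furan (cyclohexane-1,3-dione + bromomalonaldehyde). Then the B-ring aryl (from catechol) is added to the formyl group. Then ring C forms by expansion of the furan and ring A by aromatisation. The B and galloyl rings come from benzenoid starting materials.

Assumption: TBS = tert-butyldimethylsilyl and Bpin = 4,4,5,5-tetramethyl-1,3,2-dioxaborolan-2-yl; compounds 8–11 are carried as racemates or diastereomer mixtures because C2 is re-set in step 6.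

## Route

Step 1
Reactants: 1 cyclohexane-1,3-dione; 2 2-bromomalonaldehyde (2-bromopropanedial)
Product: 3 4-oxo-4,5,6,7-tetrahydro-1-benzofuran-2-carbaldehyde
Conditions: NaOAc (1.2 equiv), AcOH–H2O 4:1, 60 °C, slow addition of 1 to 2 (1.3 equiv)
Reagents that add atoms: none
Why: Feist–Bénary furan synthesis, in which the dione carbon condenses with one formyl group, the enol oxygen displaces bromide at the central carbon and loss of water aromatises the furan, leaving the second formyl group on C2 (the same 1,2-bis-electrophile behaviour bromomalonaldehyde shows in thiazole- and imidazole-5-carbaldehyde syntheses); no stereocentre is formed.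

Step 2
Reactants: 4 catechol
Product: 5 4-bromocatechol (4-bromobenzene-1,2-diol)
Conditions: NBS (1.0 equiv), HBF4·OEt2, MeCN, −30 °C → rt
Reagents that add atoms: N-bromosuccinimide, O=C1CCC(=O)N1Br
Why: Electrophilic aromatic bromination, with position 4 (para to one OH, unhindered) the most activated site, while acid-activated NBS at low temperature avoids quinone formation.

Step 3
Reactants: 5 4-bromocatechol
Product: 6 4-bromo-1,2-bis(TBSO)benzene
Conditions: TBSCl (2.4 equiv), imidazole, DMF, rt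
Reagents that add atoms: tert-butyldimethylsilyl chloride, CC(C)(C)[Si](C)(C)Cl
Why: Standard imidazole-promoted O-silylation, giving bulky aryl silyl ethers that survive organolithium, oxidation and Ir catalysis and later shield the neighbouring C–H bonds.

Step 4
Reactants: 6 4-bromo-1,2-bis(TBSO)benzene; 3 4-oxo-4,5,6,7-tetrahydro-1-benzofuran-2-carbaldehyde
Product: 8 (±)-2-{[3,4-bis(TBSO)phenyl](hydroxy)methyl}-6,7-dihydro-1-benzofuran-4(5H)-one, via aryllithium 7 (not isolated)
Conditions: n-BuLi (1.0 equiv), THF, −78 °C; cannulate into 3, THF, −78 °C; aq NH4Cl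
Reagents that add atoms: none
Why: Br/Li exchange followed by 1,2-addition, in which the furfural-type formyl group is far more electrophilic than the vinylogous-ester-like ring ketone and inverse addition keeps the aldehyde in excess; the carbinol centre (future C2) is racemic, which is harmless because it is re-set in step 6.

Step 5
Reactants: 8 (±)-2-{[3,4-bis(TBSO)phenyl](hydroxy)methyl}-6,7-dihydro-1-benzofuran-4(5H)-one
Product: 11 (±)-2-[3,4-bis(TBSO)phenyl]-5-hydroxychroman-3-one (5-hydroxyflavan-3-one), via ring-expanded hemiketal 9 (not isolated), via cross-conjugated trienone 10 (not isolated)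
Conditions: VO(acac)2 (5 mol %), t-BuOOH (1.1 equiv, decane), CH2Cl2, 0 °C → rt; then 4 Å MS, CSA (20 mol %), rt
Reagents that add atoms: tert-butyl hydroperoxide, CC(C)(C)OO (the C3 carbonyl oxygen)
Why: Proposed new method: an aromatising Achmatowicz ring expansion, in which carbinol-directed V/t-BuOOH epoxidation of the electron-richer C2=C3 furan bond opens the furan to a 2-ylidene-cyclohexane-1,3-dione, the carbinol OH closes onto either of the two equivalent ring carbonyls (five-membered furan to six-membered pyranone 9, the untouched carbonyl becoming O-5), acid expels the 8a-OH so that O1–C8a is locked in trienone 10, and a C7-to-C4 proton shift plus keto–enol tautomerism, driven by aromatisation, give 11; the closest known reaction types are the Achmatowicz rearrangement of aryl furyl carbinols and the tautomerisation of cyclohexadienones to phenols, and C2 stays racemic.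

Step 6
Reactants: 11 (±)-2-[3,4-bis(TBSO)phenyl]-5-hydroxychroman-3-one
Product: 12 (2R,3R)-2-[3,4-bis(TBSO)phenyl]chroman-3,5-diol (2,3-cis)
Conditions: (R,R)-Ts-DENEB (tethered RuCl(TsDPEN) catalyst, 1 mol %), HCO2H–Et3N 5:2, CH2Cl2, 30 °C
Reagents that add atoms: none
Why: Proposed new method: ATH-DKR of a flavan-3-one, in which the C2–H (α-keto, benzylic, α-aryloxy) epimerises rapidly through the enol in HCO2H/Et3N while the outer-sphere Ru–H/N–H hydride transfer reduces only the (2R)-ketone from the face anti to the 2-aryl group, so C3 is set by the catalyst and C2 by the resolution to give the cis-(2R,3R)-alcohol; the closest known types are Noyori–Ikariya ATH-DKR of 2-substituted tetralones and chromanones and Ru-catalysed DKR hydrogenation of α-aryl and α-aryloxy cycloalkanones, the (R,R)-catalyst being chosen by letting C2 take the place of the aryl group of acetophenone (the (S,S)-catalyst is used if the sense proves opposite).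

Step 7
Reactants: 13 4-bromophenol
Product: 14 5-bromo-2-hydroxybenzene-1,3-dicarbaldehyde
Conditions: hexamethylenetetramine (2.2 equiv), TFA, reflux, 24 h; then 4 M HCl, rt
Reagents that add atoms: hexamethylenetetramine, C1N2CN3CN1CN(C2)C3 (formyl carbons); water, O (formyl oxygens)
Why: Double Duff formylation, in which iminium ions from protonated hexamethylenetetramine attack both positions ortho to the OH (para is blocked by Br) and internal hydride transfer plus hydrolysis gives the dialdehyde.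

Step 8
Reactants: 14 5-bromo-2-hydroxybenzene-1,3-dicarbaldehyde
Product: 15 5-bromobenzene-1,2,3-triol (5-bromopyrogallol)
Conditions: 30% H2O2 (2.3 equiv), NaOH (2.0 equiv), degassed THF–H2O, 0 °C → rt, Ar
Reagents that add atoms: hydrogen peroxide, OO
Why: Double Dakin oxidation, in which hydroperoxide adds to each o-hydroxy aldehyde, the aryl group shifts 1,2 from carbon to oxygen and the aryl formates hydrolyse, installing the two missing ring oxygens, with air excluded to protect the pyrogallol.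

Step 9
Reactants: 15 5-bromobenzene-1,2,3-triol
Product: 16 5-bromo-1,2,3-tris(TBSO)benzene
Conditions: TBSCl (3.6 equiv), imidazole, DMF, 40 °C
Reagents that add atoms: tert-butyldimethylsilyl chloride, CC(C)(C)[Si](C)(C)Cl
Why: Exhaustive O-silylation, the same contiguous tris-silyl pattern that is routinely made on gallates.

Step 10
Reactants: 16 5-bromo-1,2,3-tris(TBSO)benzene
Product: 18 3,4,5-tris(TBSO)benzoic acid, via aryllithium 17 (not isolated)
Conditions: n-BuLi, THF, −78 °C; CO2 (g), −78 → 0 °C; 1 M HCl to pH 3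
Reagents that add atoms: carbon dioxide, O=C=O
Why: Br/Li exchange and carboxylation, in which the lithiated carbon has no ortho silyloxy group (so no retro-Brook shift occurs) and aryl silyl ethers survive the brief mild acid work-up.

Step 11
Reactants: 12 (2R,3R)-2-[3,4-bis(TBSO)phenyl]chroman-3,5-diol; 18 3,4,5-tris(TBSO)benzoic acid
Product: 19 (2R,3R)-2-[3,4-bis(TBSO)phenyl]chroman-3,5-diyl bis[3,4,5-tris(TBSO)benzoate]
Conditions: 18 (2.4 equiv), DCC, DMAP (0.3 equiv), CH2Cl2, 0 °C → rt
Reagents that add atoms: none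
Why: Steglich esterification acylates the only two free hydroxyls (3-OH and 5-OH) in one operation, with no C–O bond at a stereocentre broken, so (2R,3R) is retained.

Step 12
Reactants: 19 (2R,3R)-2-[3,4-bis(TBSO)phenyl]chroman-3,5-diyl bis[3,4,5-tris(TBSO)benzoate]
Product: 21 (2R,3R)-2-[3,4-bis(TBSO)phenyl]-7-hydroxychroman-3,5-diyl bis[3,4,5-tris(TBSO)benzoate], via 7-pinacolboronate 20 (not isolated)
Conditions: [Ir(OMe)(cod)]2 (3 mol %), dtbpy (6 mol %), B2pin2 (1.2 equiv), THF, 70 °C; evaporate; Oxone, acetone–THF–H2O, 0 °C, 15 min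
Reagents that add atoms: bis(pinacolato)diboron, CC1(C)OB(OC1(C)C)B1OC(C)(C)C(C)(C)O1 (Bpin of 20); potassium peroxymonosulfate (Oxone), [K+].[O-]S(=O)(=O)OO (the 7-oxygen of 21)
Why: Sterically controlled Ir-catalysed aromatic C–H borylation (Hartwig–Miyaura type) selects C7–H, the only aromatic C–H with no ortho substituent, and peroxymonosulfate turns C–B into C–OH by a B-to-O 1,2-shift under acidic conditions that spare aryl esters, silyl ethers and both stereocentres.

Step 13
Reactants: 21 (2R,3R)-2-[3,4-bis(TBSO)phenyl]-7-hydroxychroman-3,5-diyl bis[3,4,5-tris(TBSO)benzoate]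
Product: 22 (−)-epicatechin 3,5-di-O-gallate, (2R,3R)
Conditions: HF·pyridine, pyridine–THF, 0 °C → rt, Ar
Reagents that add atoms: none
Why: Fluoride-driven cleavage of all eight aryl silyl ethers in a mildly acidic medium that neither hydrolyses nor migrates the gallate esters and does not epimerise C2.

## Compound list

1 | cyclohexane-1,3-dione | O=C1CCCC(=O)C1 | starting material
2 | 2-bromomalonaldehyde (2-bromopropanedial) | O=CC(Br)C=O | starting material
3 | 4-oxo-4,5,6,7-tetrahydro-1-benzofuran-2-carbaldehyde | O=Cc1cc2c(o1)CCCC2=O | intermediate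
4 | catechol | Oc1ccccc1O | starting material
5 | 4-bromocatechol | Oc1ccc(Br)cc1O | intermediate
6 | 4-bromo-1,2-bis(TBSO)benzene | CC(C)(C)[Si](C)(C)Oc1ccc(Br)cc1O[Si](C)(C)C(C)(C)C | intermediate
7 | [3,4-bis(TBSO)phenyl]lithium | [Li]c1ccc(O[Si](C)(C)C(C)(C)C)c(O[Si](C)(C)C(C)(C)C)c1 | intermediate
8 | (±)-2-{[3,4-bis(TBSO)phenyl](hydroxy)methyl}-6,7-dihydro-1-benzofuran-4(5H)-one | OC(c1cc2c(o1)CCCC2=O)c1ccc(O[Si](C)(C)C(C)(C)C)c(O[Si](C)(C)C(C)(C)C)c1 | intermediate
9 | 2-[3,4-bis(TBSO)phenyl]-8a-hydroxy-6,7,8,8a-tetrahydro-2H-chromene-3,5-dione (diastereomer mixture) | O=C1C=C2C(=O)CCCC2(O)OC1c1ccc(O[Si](C)(C)C(C)(C)C)c(O[Si](C)(C)C(C)(C)C)c1 | intermediate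
10 | 2-[3,4-bis(TBSO)phenyl]-6,7-dihydro-2H-chromene-3,5-dione | O=C1C=C2C(=O)CCC=C2OC1c1ccc(O[Si](C)(C)C(C)(C)C)c(O[Si](C)(C)C(C)(C)C)c1 | intermediate
11 | (±)-2-[3,4-bis(TBSO)phenyl]-5-hydroxychroman-3-one | O=C1Cc2c(O)cccc2OC1c1ccc(O[Si](C)(C)C(C)(C)C)c(O[Si](C)(C)C(C)(C)C)c1 | intermediate
12 | (2R,3R)-2-[3,4-bis(TBSO)phenyl]chroman-3,5-diol | Oc1cccc2c1C[C@@H](O)[C@@H](c1ccc(O[Si](C)(C)C(C)(C)C)c(O[Si](C)(C)C(C)(C)C)c1)O2 | intermediate
13 | 4-bromophenol | Oc1ccc(Br)cc1 | starting material
14 | 5-bromo-2-hydroxybenzene-1,3-dicarbaldehyde | O=Cc1cc(Br)cc(C=O)c1O | intermediate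
15 | 5-bromobenzene-1,2,3-triol | Oc1cc(Br)cc(O)c1O | intermediate
16 | 5-bromo-1,2,3-tris(TBSO)benzene | CC(C)(C)[Si](C)(C)Oc1cc(Br)cc(O[Si](C)(C)C(C)(C)C)c1O[Si](C)(C)C(C)(C)C | intermediate
17 | [3,4,5-tris(TBSO)phenyl]lithium | [Li]c1cc(O[Si](C)(C)C(C)(C)C)c(O[Si](C)(C)C(C)(C)C)c(O[Si](C)(C)C(C)(C)C)c1 | intermediate
18 | 3,4,5-tris(TBSO)benzoic acid | OC(=O)c1cc(O[Si](C)(C)C(C)(C)C)c(O[Si](C)(C)C(C)(C)C)c(O[Si](C)(C)C(C)(C)C)c1 | intermediate
19 | (2R,3R)-2-[3,4-bis(TBSO)phenyl]chroman-3,5-diyl bis[3,4,5-tris(TBSO)benzoate] | O=C(Oc1cccc2c1C[C@@H](OC(=O)c1cc(O[Si](C)(C)C(C)(C)C)c(O[Si](C)(C)C(C)(C)C)c(O[Si](C)(C)C(C)(C)C)c1)[C@@H](c1ccc(O[Si](C)(C)C(C)(C)C)c(O[Si](C)(C)C(C)(C)C)c1)O2)c1cc(O[Si](C)(C)C(C)(C)C)c(O[Si](C)(C)C(C)(C)C)c(O[Si](C)(C)C(C)(C)C)c1 | intermediate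
20 | 7-Bpin derivative of 19, (2R,3R) | O=C(Oc1cc(B3OC(C)(C)C(C)(C)O3)cc2c1C[C@@H](OC(=O)c1cc(O[Si](C)(C)C(C)(C)C)c(O[Si](C)(C)C(C)(C)C)c(O[Si](C)(C)C(C)(C)C)c1)[C@@H](c1ccc(O[Si](C)(C)C(C)(C)C)c(O[Si](C)(C)C(C)(C)C)c1)O2)c1cc(O[Si](C)(C)C(C)(C)C)c(O[Si](C)(C)C(C)(C)C)c(O[Si](C)(C)C(C)(C)C)c1 | intermediate
21 | 7-hydroxy derivative of 19 (octa-O-TBS epicatechin 3,5-digallate), (2R,3R) | O=C(Oc1cc(O)cc2c1C[C@@H](OC(=O)c1cc(O[Si](C)(C)C(C)(C)C)c(O[Si](C)(C)C(C)(C)C)c(O[Si](C)(C)C(C)(C)C)c1)[C@@H](c1ccc(O[Si](C)(C)C(C)(C)C)c(O[Si](C)(C)C(C)(C)C)c1)O2)c1cc(O[Si](C)(C)C(C)(C)C)c(O[Si](C)(C)C(C)(C)C)c(O[Si](C)(C)C(C)(C)C)c1 | intermediate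
22 | (−)-epicatechin 3,5-di-O-gallate, (2R,3R) | O=C(Oc1cc(O)cc2c1C[C@@H](OC(=O)c1cc(O)c(O)c(O)c1)[C@@H](c1ccc(O)c(O)c1)O2)c1cc(O)c(O)c(O)c1 | target

## Step count and risk

Total step count: 13.
Longest linear sequence: 8 steps (4 → 5 → 6 → 8 → 11 → 12 → 19 → 21 → 22). The gallate branch from 13 reaches the target in 7 steps.

**Step 5 (proposed new step).** The danger is ring-chain opening of 9. If the open form aromatises first, it would cyclodehydrate to a benzofuran-type isomer instead of 11. The fallback uses known reactions only; it sets out from 8 and returns at 11. A classical Achmatowicz oxidation with m-CPBA in CH2Cl2 at 0 °C is run and hemiketal 9 is isolated. A Kishi-type ionic reduction (Et3SiH, TFA, CH2Cl2, −40 °C) then replaces the 8a-OH by H. This locks O1–C8a as a plain ether in 2-[3,4-bis(TBSO)phenyl]-6,7,8,8a-tetrahydro-2H-chromene-3,5-dione F1. DDQ dehydrogenation (dioxane, rt → 60 °C) removes the allylic α-oxy hydride at C8a, and the resulting dienone tautomerises to 11.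

**Step 6 (proposed new step).** The danger is low enantioselectivity on a ketone that carries no aryl group directly on the carbonyl. The fallback sets out from 11 and returns at 12. L-Selectride (2.2 equiv, THF, −78 °C) is the reagent known to convert flavan-3-ones into 2,3-cis-flavan-3-ols. It gives the racemic cis-diol, that is 12 together with its mirror image (2S,3S)-2-[3,4-bis(TBSO)phenyl]chroman-3,5-diol F2. Preparative chiral SFC delivers 12 and F2 is discarded.

**Step 12.** The danger is slow or unselective borylation of a very large, crowded substrate. The fallback sets out from 12 and returns at 20, moving the C–H functionalisation ahead of the acylation.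
- HBpin (2.2 equiv, THF, rt) masks both hydroxyls as the 3,5-bis(O-Bpin) ether F3.
- [Ir(OMe)(cod)]2/dtbpy/B2pin2 (THF, 60 °C) borylates C7 of this much smaller molecule to the 3,5-bis(O-Bpin)-7-Bpin compound F4.
- Methanol cleaves the two B–O bonds to (2R,3R)-2-[3,4-bis(TBSO)phenyl]-7-Bpin-chroman-3,5-diol F5.
- DCC/DMAP esterification with 18 gives 20, which is oxidised with Oxone as in step 12.

## Further compounds

F1 | step 5 | 2-[3,4-bis(TBSO)phenyl]-6,7,8,8a-tetrahydro-2H-chromene-3,5-dione (diastereomer mixture) | O=C1C=C2C(=O)CCCC2OC1c1ccc(O[Si](C)(C)C(C)(C)C)c(O[Si](C)(C)C(C)(C)C)c1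
F2 | step 6 | (2S,3S)-2-[3,4-bis(TBSO)phenyl]chroman-3,5-diol | Oc1cccc2c1C[C@H](O)[C@H](c1ccc(O[Si](C)(C)C(C)(C)C)c(O[Si](C)(C)C(C)(C)C)c1)O2
F3 | step 12 | (2R,3R)-2-[3,4-bis(TBSO)phenyl]-3,5-bis(Bpin-oxy)chroman | CC1(C)OB(Oc2cccc3c2C[C@@H](OB2OC(C)(C)C(C)(C)O2)[C@@H](c2ccc(O[Si](C)(C)C(C)(C)C)c(O[Si](C)(C)C(C)(C)C)c2)O3)OC1(C)C
F4 | step 12 | (2R,3R)-2-[3,4-bis(TBSO)phenyl]-7-Bpin-3,5-bis(Bpin-oxy)chroman | CC1(C)OB(Oc2cc(B4OC(C)(C)C(C)(C)O4)cc3c2C[C@@H](OB2OC(C)(C)C(C)(C)O2)[C@@H](c2ccc(O[Si](C)(C)C(C)(C)C)c(O[Si](C)(C)C(C)(C)C)c2)O3)OC1(C)C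
F5 | step 12 | (2R,3R)-2-[3,4-bis(TBSO)phenyl]-7-Bpin-chroman-3,5-diol | Oc1cc(B3OC(C)(C)C(C)(C)O3)cc2c1C[C@@H](O)[C@@H](c1ccc(O[Si](C)(C)C(C)(C)C)c(O[Si](C)(C)C(C)(C)C)c1)O2
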